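**Strategy.** The 7‑methoxycyclohexa‑2,5‑dien‑8‑one ring is read as a masked 3‑oxido‑hexatriene: its carbonyl (C8), enol‑ether alkene (C6=C7) and enone alkene (C9=C10) are cross‑conjugated, and the spiro carbon C5 and C10 are the triene termini. The carbocycle is therefore closed last, by forming C5–C10. γ‑Deprotonation of an acyclic (1E,4Z)‑1,4‑dimethoxypenta‑1,4‑dien‑3‑one hung on C3 of the finished oxolane should give a lithium trienolate that undergoes 6π‑electrocyclisation and expels methoxide, creating the quaternary spiro stereocentre on the face opposite both flanking oxolane substituents. The oxolane comes from two Evans aldols (C4; C2/Cβ) and a benzylic‑cation etherification (C5).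

Key step: step 21

Abbreviations: TBS = tert‑butyldimethylsilyl; TIPS = triisopropylsilyl; ArT = 3‑methoxy‑4‑(TIPS‑oxy)phenyl; Ar'O = 4‑[3‑(TBS‑oxy)propyl]‑2‑methoxyphenoxy. Oxolane locants: O1, C2 (carries the aryloxy side chain, whose first carbon is Cβ), C3, C4 (CH2OTBS), C5 (ArT).

Assumption (chemistry): the configuration at oxolane C3 in 27–33 and the C=C(OMe) geometry in 30–33 are erased in step 21, where C3 becomes trigonal; these compounds are drawn as the expected major isomers and minor isomers are carried along.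

**Step 1**
Reactants: 1 vanillin
Product: 2 3‑methoxy‑4‑(TIPS‑oxy)benzaldehyde
Conditions: TIPSCl, imidazole, DMF, rt
Reagents that add atoms: triisopropylsilyl chloride, CC(C)[Si](Cl)(C(C)C)C(C)C
Why: Phenol silylation; the TIPS aryl ether is chosen because it should survive the basic and nucleophilic steps and still fall to fluoride at the end.

**Step 2**
Reactants: 3 (S)‑4‑benzyloxazolidin‑2‑one; 4 pent‑4‑enoyl chloride
Product: 6 (S)‑4‑benzyl‑3‑(pent‑4‑enoyl)oxazolidin‑2‑one, via lithium oxazolidinide 5 (not isolated)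
Conditions: n‑BuLi, THF, −78 °C; then 4, −78 → 0 °C
Reagents that add atoms: none
Why: Standard N‑acylation of a lithiated Evans auxiliary with an acid chloride.

**Step 3**
Reactants: 6 (S)‑4‑benzyl‑3‑(pent‑4‑enoyl)oxazolidin‑2‑one; 2 3‑methoxy‑4‑(TIPS‑oxy)benzaldehyde
Product: 8 (S)‑4‑benzyl‑3‑[(2S)‑2‑[(S)‑hydroxy(ArT)methyl]pent‑4‑enoyl]oxazolidin‑2‑one, via dibutylboron Z‑enolate 7 (not isolated)
Conditions: Bu2BOTf, iPr2NEt, CH2Cl2, −78 → 0 °C; then 2, −78 → 0 °C; pH 7 buffer, MeOH, H2O2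
Reagents that add atoms: none
Why: Evans syn‑aldol through a Zimmerman–Traxler transition state of the Z‑boron enolate; the (S)‑auxiliary sets the future oxolane C4, and the benzylic carbinol centre is reset later.

**Step 4**
Reactants: 8 Evans aldol adduct
Product: 9 (1S,2R)‑2‑allyl‑1‑ArT‑propane‑1,3‑diol
Conditions: LiBH4, MeOH (1 equiv), THF, 0 °C
Reagents that add atoms: none
Why: Reductive cleavage of the N‑acyl oxazolidinone to the primary alcohol without touching the alkene or silyl ether.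

**Step 5**
Reactants: 9 (1S,2R)‑2‑allyl‑1‑ArT‑propane‑1,3‑diol
Product: 10 (1S,2R)‑2‑allyl‑1,3‑bis(TBS‑oxy)‑1‑ArT‑propane
Conditions: TBSOTf, 2,6‑lutidine, CH2Cl2, −78 → 0 °C
Reagents that add atoms: tert‑butyldimethylsilyl triflate, CC(C)(C)[Si](C)(C)OS(=O)(=O)C(F)(F)F
Why: Exhaustive silylation; the benzylic TBS ether doubles as the latent leaving group for step 12.

**Step 6**
Reactants: 10 bis‑TBS ether
Product: 12 (3R,4S)‑4‑(TBS‑oxy)‑3‑[(TBS‑oxy)methyl]‑4‑ArT‑butanal, via vicinal diol 11 (not isolated)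
Conditions: OsO4 (2 mol %), NaIO4, 2,6‑lutidine, dioxane/H2O, rt
Reagents that add atoms: sodium periodate (terminal oxidant; carbonyl oxygen delivered via catalytic OsO4), [Na+].[O-]I(=O)(=O)=O
Why: Lemieux–Johnson cleavage of the terminal alkene, used instead of ozone to spare the electron‑rich arene.

**Step 7**
Reactants: 12 (3R,4S)‑butanal
Product: 13 (3R,4S)‑4‑(TBS‑oxy)‑3‑[(TBS‑oxy)methyl]‑4‑ArT‑2‑methylidenebutanal
Conditions: 37% aq. CH2O, pyrrolidine (10 mol %), propionic acid (10 mol %), i‑PrOH, 45 °C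
Reagents that add atoms: formaldehyde, C=O
Why: Organocatalytic α‑methylenation (Mannich condensation–elimination via the enamine); the new sp2 carbon becomes dienone C6 and keeps oxolane C3 free of a stereocentre.

**Step 8**
Reactants: 14 (R)‑4‑benzyloxazolidin‑2‑one; 15 bromoacetyl bromide
Product: 17 (R)‑4‑benzyl‑3‑(2‑bromoacetyl)oxazolidin‑2‑one, via lithium oxazolidinide 16 (not isolated)
Conditions: n‑BuLi, THF, −78 °C; then 15, −78 °C
Reagents that add atoms: none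
Why: N‑acylation of the lithiated auxiliary; the acyl bromide reacts far faster than the alkyl bromide.

**Step 9**
Reactants: 17 (R)‑4‑benzyl‑3‑(2‑bromoacetyl)oxazolidin‑2‑one; 18 4‑(3‑hydroxypropyl)‑2‑methoxyphenol (dihydroconiferyl alcohol)
Product: 19 (R)‑4‑benzyl‑3‑{2‑[4‑(3‑hydroxypropyl)‑2‑methoxyphenoxy]acetyl}oxazolidin‑2‑one
Conditions: K2CO3, acetone, 0 °C → rt
Reagents that add atoms: none
Why: Williamson etherification; only the phenol is deprotonated by carbonate and SN2 at the α‑bromo imide should outrun acyl transfer.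

**Step 10**
Reactants: 19 hydroxypropyl glycolate imide
Product: 20 (R)‑4‑benzyl‑3‑[2‑(Ar'O)acetyl]oxazolidin‑2‑one
Conditions: TBSCl, imidazole, DMF, rt
Reagents that add atoms: tert‑butyldimethylsilyl chloride, CC(C)(C)[Si](C)(C)Cl
Why: Routine silylation of the primary alcohol before the boron aldol.

**Step 11**
Reactants: 20 (R)‑4‑benzyl‑3‑[2‑(Ar'O)acetyl]oxazolidin‑2‑one; 13 (3R,4S)‑2‑methylidenebutanal
Product: 22 (R)‑4‑benzyl‑3‑[(2R,3S,5R,6S)‑2‑(Ar'O)‑3‑hydroxy‑4‑methylidene‑6‑(TBS‑oxy)‑5‑[(TBS‑oxy)methyl]‑6‑ArT‑hexanoyl]oxazolidin‑2‑one, via dibutylboron Z‑enolate 21 (not isolated)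
Conditions: Bu2BOTf, iPr2NEt, CH2Cl2, −78 → 0 °C; then 13, −78 → 0 °C; pH 7 buffer, MeOH, H2O2
Reagents that add atoms: none
Why: Evans syn glycolate aldol; the (R)‑auxiliary sets both the carbinol (future oxolane C2) and the aryloxy carbon Cβ in the threo relationship of the target, the remote C4 centre of the enal having little say.

**Step 12**
Reactants: 22 glycolate aldol adduct
Product: 23 (R)‑4‑benzyl‑3‑{(2R)‑2‑(Ar'O)‑2‑[(2S,4R,5S)‑3‑methylidene‑4‑[(TBS‑oxy)methyl]‑5‑ArT‑oxolan‑2‑yl]acetyl}oxazolidin‑2‑one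
Conditions: Bi(OTf)3 (5 mol %), 4 Å MS, CH2Cl2, −20 → 0 °C
Reagents that add atoms: none
Why: SN1 etherification: the benzylic TBS ether ionises to a p‑silyloxybenzyl cation that the only free hydroxyl traps in a 5‑exo closure, and C5 is set with the aryl group trans to the C4 substituent by the planar cation (reversible ionisation), not by the configuration of 22.

**Step 13**
Reactants: 23 oxolane imide
Product: 24 (2S)‑2‑(Ar'O)‑2‑[(2S,4R,5S)‑3‑methylidene‑4‑[(TBS‑oxy)methyl]‑5‑ArT‑oxolan‑2‑yl]ethan‑1‑ol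
Conditions: LiBH4, MeOH (1 equiv), THF, 0 °C
Reagents that add atoms: none
Why: Reductive removal of the second auxiliary unveils the side‑chain CH2OH at the correct oxidation level.

**Step 14**
Reactants: 24 primary alcohol
Product: 25 (2S,4R,5S)‑2‑[(1S)‑1‑(Ar'O)‑2‑(TBS‑oxy)ethyl]‑3‑methylidene‑4‑[(TBS‑oxy)methyl]‑5‑ArT‑oxolane
Conditions: TBSCl, imidazole, DMF, rt
Reagents that add atoms: tert‑butyldimethylsilyl chloride, CC(C)(C)[Si](C)(C)Cl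
Why: Protection so that the alcohol made in step 15 is the only one that can be oxidised.

**Step 15**
Reactants: 25 3‑methylidene oxolane
Product: 27 [(2S,3S,4R,5S)‑2‑[(1S)‑1‑(Ar'O)‑2‑(TBS‑oxy)ethyl]‑4‑[(TBS‑oxy)methyl]‑5‑ArT‑oxolan‑3‑yl]methanol, via B‑alkyl‑9‑BBN 26 (not isolated)
Conditions: 9‑BBN, THF, 0 → 50 °C; then 3 M NaOH, 30% H2O2, 0 °C
Reagents that add atoms: hydrogen peroxide, OO
Why: Anti‑Markovnikov hydroboration–oxidation of the 1,1‑disubstituted alkene; borane should approach anti to the C2 and C4 substituents, giving the (3S) epimer, but either epimer serves.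

**Step 16**
Reactants: 27 oxolan‑3‑ylmethanol
Product: 28 (2S,3R,4R,5S)‑2‑[(1S)‑1‑(Ar'O)‑2‑(TBS‑oxy)ethyl]‑4‑[(TBS‑oxy)methyl]‑5‑ArT‑oxolane‑3‑carbaldehyde
Conditions: Dess–Martin periodinane, CH2Cl2, 0 °C → rt
Reagents that add atoms: none
Why: Dess–Martin oxidation of the only free alcohol; epimerisation at C3 would be harmless.

**Step 17**
Reactants: 28 oxolane‑3‑carbaldehyde; 29 methyl 2‑(dimethoxyphosphoryl)‑2‑methoxyacetate
Product: 30 methyl (Z)‑3‑[(2S,3S,4R,5S)‑2‑[(1S)‑1‑(Ar'O)‑2‑(TBS‑oxy)ethyl]‑4‑[(TBS‑oxy)methyl]‑5‑ArT‑oxolan‑3‑yl]‑2‑methoxyprop‑2‑enoate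
Conditions: LiCl, DBU, MeCN, 0 °C → rt
Reagents that add atoms: none
Why: Horner–Wadsworth–Emmons olefination under mild Masamune–Roush conditions installs dienone C6=C7 with its methoxy group; the Z isomer should predominate and the ratio does not matter.

**Step 18**
Reactants: 30 α‑methoxyacrylate
Product: 31 (Z)‑3‑[(2S,3S,4R,5S)‑2‑[(1S)‑1‑(Ar'O)‑2‑(TBS‑oxy)ethyl]‑4‑[(TBS‑oxy)methyl]‑5‑ArT‑oxolan‑3‑yl]‑N,2‑dimethoxy‑N‑methylprop‑2‑enamide
Conditions: MeNH(OMe)·HCl, i‑PrMgCl, THF, −20 → 0 °C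
Reagents that add atoms: N,O‑dimethylhydroxylamine hydrochloride, CNOC.Cl
Why: Direct ester‑to‑Weinreb‑amide aminolysis with the magnesium amide.

**Step 19**
Reactants: 31 Weinreb amide
Product: 32 (Z)‑5‑[(2S,3S,4R,5S)‑2‑[(1S)‑1‑(Ar'O)‑2‑(TBS‑oxy)ethyl]‑4‑[(TBS‑oxy)methyl]‑5‑ArT‑oxolan‑3‑yl]‑4‑methoxypent‑4‑en‑1‑yn‑3‑one
Conditions: HC≡CMgBr, THF, 0 °C; poured into cold 0.5 M aq. HCl
Reagents that add atoms: ethynylmagnesium bromide, C#C[Mg]Br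
Why: Weinreb ketone synthesis; the chelated tetrahedral intermediate prevents over‑addition and the acidic quench keeps the released amine from adding to the ynone.

**Step 20**
Reactants: 32 ynone
Product: 33 (1E,4Z)‑5‑[(2S,3S,4R,5S)‑2‑[(1S)‑1‑(Ar'O)‑2‑(TBS‑oxy)ethyl]‑4‑[(TBS‑oxy)methyl]‑5‑ArT‑oxolan‑3‑yl]‑1,4‑dimethoxypenta‑1,4‑dien‑3‑one
Conditions: MeOH (10 equiv), PMe3 (10 mol %), CH2Cl2, 0 °C → rt
Reagents that add atoms: methanol, CO
Why: Phosphine‑catalysed oxa‑Michael addition of methanol to the terminal ynone gives the (E)‑β‑methoxy enone, which puts a leaving group on the carbon that becomes C10.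

**Step 21**
Reactants: 33 (1E,4Z)‑1,4‑dimethoxypenta‑1,4‑dien‑3‑one
Product: 36 (1S,3S,4R,5S)‑1‑[(1S)‑1‑(Ar'O)‑2‑(TBS‑oxy)ethyl]‑7‑methoxy‑4‑[(TBS‑oxy)methyl]‑3‑ArT‑2‑oxaspiro[4.5]deca‑6,9‑dien‑8‑one, via lithium trienolate 34 (not isolated), via lithium methoxycyclohexadienolate 35 (not isolated)
Conditions: LiHMDS (1.3 equiv), THF, −78 → 0 °C; AcOH quench
Reagents that add atoms: none
Why: Proposed new method: LiHMDS should remove the vinylogous γ‑hydrogen at oxolane C3 and, with lithium bridging the enolate oxygen and the adjacent methoxy group, give the (3Z)‑3‑oxido‑hexatriene 34, whose termini (oxolane C3 and the methoxy‑bearing C1) join by thermal disrotatory 6π‑electrocyclisation; the β‑methoxy cyclohexadienolate 35 then loses LiOMe by E1cB to deliver the cross‑conjugated dienone. The closest known reaction type is the oxyanion‑accelerated 6π‑electrocyclisation of 3‑oxido‑trienes generated from cyclobutenones and alkenyllithiums, which runs below room temperature, combined with the familiar addition–elimination chemistry of β‑alkoxy enones; what is new is generating the trienolate by γ‑deprotonation and ending at a quaternary spiro centre. The six‑membered carbocycle is closed by this pericyclic C–C bond formation, formally a 6‑endo vinylogous addition–elimination. The only lasting new stereocentre, the spiro carbon, is set by the oxolane: C3 is trigonal in 34 and both neighbours, C2 and C4, carry their large substituents on the same face, so the other triene terminus should bond on the opposite face (that of H‑2 and H‑4), which is the (5S) configuration; the methoxy‑bearing centre of 35 is destroyed. The step needs exclusive γ‑deprotonation (C3–H is the only acidified C–H), the Z enolate (secured by Li chelation) and ring closure faster than β‑elimination of the ring oxygen, which the poor overlap of the endocyclic C2–O bond with the exocyclic π‑system should disfavour.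

**Step 22**
Reactants: 36 tetrasilylated spirodienone
Product: 37 (1S,3S,4R,5S)‑3‑(4‑hydroxy‑3‑methoxyphenyl)‑1‑{(1S)‑2‑hydroxy‑1‑[4‑(3‑hydroxypropyl)‑2‑methoxyphenoxy]ethyl}‑4‑(hydroxymethyl)‑7‑methoxy‑2‑oxaspiro[4.5]deca‑6,9‑dien‑8‑one (CNP0252711.1)
Conditions: HF·pyridine, pyridine, THF, 0 °C → rt; Me3SiOMe quench
Reagents that add atoms: none
Why: Buffered fluoride cleaves the three primary TBS ethers and the aryl TIPS ether in one operation under conditions mild enough to spare the enol ether and dienone.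

**Compound list**

1 | vanillin | COc1cc(C=O)ccc1O | starting material
2 | 3‑methoxy‑4‑(TIPS‑oxy)benzaldehyde | COc1cc(C=O)ccc1O[Si](C(C)C)(C(C)C)C(C)C | intermediate
3 | (S)‑4‑benzyloxazolidin‑2‑one | O=C1N[C@@H](Cc2ccccc2)CO1 | starting material
4 | pent‑4‑enoyl chloride | C=CCCC(Cl)=O | starting material
5 | lithium (S)‑4‑benzyl‑2‑oxooxazolidin‑3‑ide | [Li]N1[C@@H](Cc2ccccc2)COC1=O | intermediate
6 | (S)‑4‑benzyl‑3‑(pent‑4‑enoyl)oxazolidin‑2‑one | C=CCCC(=O)N1[C@@H](Cc2ccccc2)COC1=O | intermediate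
7 | dibutylboron (Z)‑enolate of 6 | C=CC/C=C(\OB(CCCC)CCCC)N1[C@@H](Cc2ccccc2)COC1=O | intermediate
8 | (S)‑4‑benzyl‑3‑[(2S)‑2‑[(S)‑hydroxy(ArT)methyl]pent‑4‑enoyl]oxazolidin‑2‑one | C=CC[C@H](C(=O)N1[C@@H](Cc2ccccc2)COC1=O)[C@H](O)c1ccc(O[Si](C(C)C)(C(C)C)C(C)C)c(OC)c1 | intermediate
9 | (1S,2R)‑2‑allyl‑1‑ArT‑propane‑1,3‑diol | C=CC[C@H](CO)[C@H](O)c1ccc(O[Si](C(C)C)(C(C)C)C(C)C)c(OC)c1 | intermediate
10 | (1S,2R)‑2‑allyl‑1,3‑bis(TBS‑oxy)‑1‑ArT‑propane | C=CC[C@H](CO[Si](C)(C)C(C)(C)C)[C@H](O[Si](C)(C)C(C)(C)C)c1ccc(O[Si](C(C)C)(C(C)C)C(C)C)c(OC)c1 | intermediate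
11 | (4R,5S)‑5‑(TBS‑oxy)‑4‑[(TBS‑oxy)methyl]‑5‑ArT‑pentane‑1,2‑diol (both C2 epimers) | OCC(O)C[C@H](CO[Si](C)(C)C(C)(C)C)[C@H](O[Si](C)(C)C(C)(C)C)c1ccc(O[Si](C(C)C)(C(C)C)C(C)C)c(OC)c1 | intermediate
12 | (3R,4S)‑4‑(TBS‑oxy)‑3‑[(TBS‑oxy)methyl]‑4‑ArT‑butanal | O=CC[C@H](CO[Si](C)(C)C(C)(C)C)[C@H](O[Si](C)(C)C(C)(C)C)c1ccc(O[Si](C(C)C)(C(C)C)C(C)C)c(OC)c1 | intermediate
13 | (3R,4S)‑4‑(TBS‑oxy)‑3‑[(TBS‑oxy)methyl]‑4‑ArT‑2‑methylidenebutanal | C=C(C=O)[C@H](CO[Si](C)(C)C(C)(C)C)[C@H](O[Si](C)(C)C(C)(C)C)c1ccc(O[Si](C(C)C)(C(C)C)C(C)C)c(OC)c1 | intermediate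
14 | (R)‑4‑benzyloxazolidin‑2‑one | O=C1N[C@H](Cc2ccccc2)CO1 | starting material
15 | bromoacetyl bromide | BrCC(Br)=O | starting material
16 | lithium (R)‑4‑benzyl‑2‑oxooxazolidin‑3‑ide | [Li]N1[C@H](Cc2ccccc2)COC1=O | intermediate
17 | (R)‑4‑benzyl‑3‑(2‑bromoacetyl)oxazolidin‑2‑one | BrCC(=O)N1[C@H](Cc2ccccc2)COC1=O | intermediate
18 | 4‑(3‑hydroxypropyl)‑2‑methoxyphenol (dihydroconiferyl alcohol) | COc1cc(CCCO)ccc1O | starting material
19 | (R)‑4‑benzyl‑3‑{2‑[4‑(3‑hydroxypropyl)‑2‑methoxyphenoxy]acetyl}oxazolidin‑2‑one | COc1cc(CCCO)ccc1OCC(=O)N1[C@H](Cc2ccccc2)COC1=O | intermediate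
20 | (R)‑4‑benzyl‑3‑[2‑(Ar'O)acetyl]oxazolidin‑2‑one | COc1cc(CCCO[Si](C)(C)C(C)(C)C)ccc1OCC(=O)N1[C@H](Cc2ccccc2)COC1=O | intermediate
21 | dibutylboron (Z)‑enolate of 20 | COc1cc(CCCO[Si](C)(C)C(C)(C)C)ccc1O/C=C(\OB(CCCC)CCCC)N1[C@H](Cc2ccccc2)COC1=O | intermediate
22 | (R)‑4‑benzyl‑3‑[(2R,3S,5R,6S)‑2‑(Ar'O)‑3‑hydroxy‑4‑methylidene‑6‑(TBS‑oxy)‑5‑[(TBS‑oxy)methyl]‑6‑ArT‑hexanoyl]oxazolidin‑2‑one | C=C([C@H](O)[C@H](C(=O)N1[C@H](Cc2ccccc2)COC1=O)Oc1ccc(CCCO[Si](C)(C)C(C)(C)C)cc1OC)[C@H](CO[Si](C)(C)C(C)(C)C)[C@H](O[Si](C)(C)C(C)(C)C)c1ccc(O[Si](C(C)C)(C(C)C)C(C)C)c(OC)c1 | intermediate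
23 | (R)‑4‑benzyl‑3‑{(2R)‑2‑(Ar'O)‑2‑[(2S,4R,5S)‑3‑methylidene‑4‑[(TBS‑oxy)methyl]‑5‑ArT‑oxolan‑2‑yl]acetyl}oxazolidin‑2‑one | C=C1[C@H](CO[Si](C)(C)C(C)(C)C)[C@@H](c2ccc(O[Si](C(C)C)(C(C)C)C(C)C)c(OC)c2)O[C@@H]1[C@H](C(=O)N1[C@H](Cc2ccccc2)COC1=O)Oc1ccc(CCCO[Si](C)(C)C(C)(C)C)cc1OC | intermediate
24 | (2S)‑2‑(Ar'O)‑2‑[(2S,4R,5S)‑3‑methylidene‑4‑[(TBS‑oxy)methyl]‑5‑ArT‑oxolan‑2‑yl]ethan‑1‑ol | C=C1[C@H](CO[Si](C)(C)C(C)(C)C)[C@@H](c2ccc(O[Si](C(C)C)(C(C)C)C(C)C)c(OC)c2)O[C@@H]1[C@H](CO)Oc1ccc(CCCO[Si](C)(C)C(C)(C)C)cc1OC | intermediate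
25 | (2S,4R,5S)‑2‑[(1S)‑1‑(Ar'O)‑2‑(TBS‑oxy)ethyl]‑3‑methylidene‑4‑[(TBS‑oxy)methyl]‑5‑ArT‑oxolane | C=C1[C@H](CO[Si](C)(C)C(C)(C)C)[C@@H](c2ccc(O[Si](C(C)C)(C(C)C)C(C)C)c(OC)c2)O[C@@H]1[C@H](CO[Si](C)(C)C(C)(C)C)Oc1ccc(CCCO[Si](C)(C)C(C)(C)C)cc1OC | intermediate
26 | B‑alkyl‑9‑BBN adduct of 25 (boron on the former exocyclic CH2, 3R) | C(B1C2CCCC1CCC2)[C@@H]1[C@H](CO[Si](C)(C)C(C)(C)C)[C@@H](c2ccc(O[Si](C(C)C)(C(C)C)C(C)C)c(OC)c2)O[C@@H]1[C@H](CO[Si](C)(C)C(C)(C)C)Oc1ccc(CCCO[Si](C)(C)C(C)(C)C)cc1OC | intermediate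
27 | [(2S,3S,4R,5S)‑2‑[(1S)‑1‑(Ar'O)‑2‑(TBS‑oxy)ethyl]‑4‑[(TBS‑oxy)methyl]‑5‑ArT‑oxolan‑3‑yl]methanol | OC[C@@H]1[C@H](CO[Si](C)(C)C(C)(C)C)[C@@H](c2ccc(O[Si](C(C)C)(C(C)C)C(C)C)c(OC)c2)O[C@@H]1[C@H](CO[Si](C)(C)C(C)(C)C)Oc1ccc(CCCO[Si](C)(C)C(C)(C)C)cc1OC | intermediate
28 | (2S,3R,4R,5S)‑2‑[(1S)‑1‑(Ar'O)‑2‑(TBS‑oxy)ethyl]‑4‑[(TBS‑oxy)methyl]‑5‑ArT‑oxolane‑3‑carbaldehyde | O=C[C@@H]1[C@H](CO[Si](C)(C)C(C)(C)C)[C@@H](c2ccc(O[Si](C(C)C)(C(C)C)C(C)C)c(OC)c2)O[C@@H]1[C@H](CO[Si](C)(C)C(C)(C)C)Oc1ccc(CCCO[Si](C)(C)C(C)(C)C)cc1OC | intermediate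
29 | methyl 2‑(dimethoxyphosphoryl)‑2‑methoxyacetate | COC(=O)C(OC)P(=O)(OC)OC | starting material
30 | methyl (Z)‑2‑methoxy‑3‑[(2S,3S,4R,5S)‑oxolan‑3‑yl]prop‑2‑enoate (oxolane substituted as in 27) | COC(=O)/C(OC)=C/[C@@H]1[C@H](CO[Si](C)(C)C(C)(C)C)[C@@H](c2ccc(O[Si](C(C)C)(C(C)C)C(C)C)c(OC)c2)O[C@@H]1[C@H](CO[Si](C)(C)C(C)(C)C)Oc1ccc(CCCO[Si](C)(C)C(C)(C)C)cc1OC | intermediate
31 | (Z)‑N,2‑dimethoxy‑N‑methyl‑3‑[(2S,3S,4R,5S)‑oxolan‑3‑yl]prop‑2‑enamide (oxolane substituted as in 27) | CON(C)C(=O)/C(OC)=C/[C@@H]1[C@H](CO[Si](C)(C)C(C)(C)C)[C@@H](c2ccc(O[Si](C(C)C)(C(C)C)C(C)C)c(OC)c2)O[C@@H]1[C@H](CO[Si](C)(C)C(C)(C)C)Oc1ccc(CCCO[Si](C)(C)C(C)(C)C)cc1OC | intermediate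
32 | (Z)‑4‑methoxy‑5‑[(2S,3S,4R,5S)‑oxolan‑3‑yl]pent‑4‑en‑1‑yn‑3‑one (oxolane substituted as in 27) | C#CC(=O)/C(OC)=C/[C@@H]1[C@H](CO[Si](C)(C)C(C)(C)C)[C@@H](c2ccc(O[Si](C(C)C)(C(C)C)C(C)C)c(OC)c2)O[C@@H]1[C@H](CO[Si](C)(C)C(C)(C)C)Oc1ccc(CCCO[Si](C)(C)C(C)(C)C)cc1OC | intermediate
33 | (1E,4Z)‑1,4‑dimethoxy‑5‑[(2S,3S,4R,5S)‑oxolan‑3‑yl]penta‑1,4‑dien‑3‑one (oxolane substituted as in 27) | CO/C=C/C(=O)/C(OC)=C/[C@@H]1[C@H](CO[Si](C)(C)C(C)(C)C)[C@@H](c2ccc(O[Si](C(C)C)(C(C)C)C(C)C)c(OC)c2)O[C@@H]1[C@H](CO[Si](C)(C)C(C)(C)C)Oc1ccc(CCCO[Si](C)(C)C(C)(C)C)cc1OC | intermediate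
34 | lithium (1E,3Z)‑1,4‑dimethoxy‑5‑(oxolan‑3‑ylidene)penta‑1,3‑dien‑3‑olate (exocyclic C=C geometry not fixed) | CO/C=C/C(O[Li])=C(OC)\C=C1[C@H](CO[Si](C)(C)C(C)(C)C)[C@@H](c2ccc(O[Si](C(C)C)(C(C)C)C(C)C)c(OC)c2)O[C@@H]1[C@H](CO[Si](C)(C)C(C)(C)C)Oc1ccc(CCCO[Si](C)(C)C(C)(C)C)cc1OC | intermediate
35 | lithium (5S)‑7,10‑dimethoxy‑2‑oxaspiro[4.5]deca‑6,8‑dien‑8‑olate, substituted as 36 (C10 epimers) | COC1=C[C@]2(C(OC)C=C1O[Li])[C@H](CO[Si](C)(C)C(C)(C)C)[C@@H](c1ccc(O[Si](C(C)C)(C(C)C)C(C)C)c(OC)c1)O[C@@H]2[C@H](CO[Si](C)(C)C(C)(C)C)Oc1ccc(CCCO[Si](C)(C)C(C)(C)C)cc1OC | intermediate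
36 | (1S,3S,4R,5S)‑1‑[(1S)‑1‑(Ar'O)‑2‑(TBS‑oxy)ethyl]‑7‑methoxy‑4‑[(TBS‑oxy)methyl]‑3‑ArT‑2‑oxaspiro[4.5]deca‑6,9‑dien‑8‑one | COC1=C[C@]2(C=CC1=O)[C@H](CO[Si](C)(C)C(C)(C)C)[C@@H](c1ccc(O[Si](C(C)C)(C(C)C)C(C)C)c(OC)c1)O[C@@H]2[C@H](CO[Si](C)(C)C(C)(C)C)Oc1ccc(CCCO[Si](C)(C)C(C)(C)C)cc1OC | intermediate
37 | (1S,3S,4R,5S)‑3‑(4‑hydroxy‑3‑methoxyphenyl)‑1‑{(1S)‑2‑hydroxy‑1‑[4‑(3‑hydroxypropyl)‑2‑methoxyphenoxy]ethyl}‑4‑(hydroxymethyl)‑7‑methoxy‑2‑oxaspiro[4.5]deca‑6,9‑dien‑8‑one (CNP0252711.1) | COC1=C[C@]2(C=CC1=O)[C@H](CO)[C@@H](c1ccc(O)c(OC)c1)O[C@@H]2[C@H](CO)Oc1ccc(CCCO)cc1OC | target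

**Totals.** Total step count: 22. Longest linear sequence: 18 steps (1, 3–7, 11–22).

**Steps most likely to fail**

1. Step 21 (key step, proposed new method). What may go wrong: the C3 carbanion may expel the ring oxygen by β‑elimination and open the oxolane; the enolate may form with the wrong geometry, so that the triene termini cannot meet; or closure onto the fully substituted terminus may be too slow, so that the trienolate only reprotonates. The fallback uses known chemistry, the gold(I)‑catalysed carbocyclisation of silyl enol ethers onto alkynes (Conia‑ene type), and avoids any free carbanion. It sets out from ynone 32, which is converted with TBSOTf and iPr2NEt (CH2Cl2, −78 → 0 °C) into the (Z)‑tert‑butyldimethylsilyl dienol ether of the ynone F1. Cationic gold ([JohnPhosAu(MeCN)]SbF6, 5 mol %, CH2Cl2, MeOH 1.5 equiv, 0 °C) then activates the alkyne for 6‑endo‑dig attack by the γ‑carbon of the dienol ether (oxolane C3), again on the face anti to the C2 and C4 substituents. Protodeauration and loss of the silyl group to methanol return the route at 36.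

2. Step 12. What may go wrong: the Lewis acid may strip the primary silyl ethers, the cation may eliminate to a styrene, or the aryl group may be delivered with poor trans selectivity relative to C4. The fallback closes the ring through a neutral p‑quinone methide instead of a silyl‑capped cation. It sets out from 22: the aryl TIPS ether is removed selectively (TBAF, AcOH, THF, −20 °C) to give the free phenol F2. On gentle warming with a trace of PPTS this loses silanol to the p‑quinone methide F3, which is trapped reversibly by the C2 hydroxyl in an intramolecular oxa‑Michael addition to give the thermodynamically preferred 4,5‑trans oxolane phenol F4. Re‑silylation (TIPSCl, imidazole) returns the route at 23.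

3. Step 22. What may go wrong: the enol ether may hydrolyse, or the liberated alcohols (the C4 hydroxymethyl lies next to the methoxy‑enone) may undergo conjugate addition while four silyl ethers are cleaved on the finished spirodienone. The fallback moves the hard deprotection ahead of the ring closure and carries labile groups through it. It sets out from 33, which is desilylated with HF·pyridine to the tetraol F5 and persilylated (TMSCl, Et3N, CH2Cl2) to the tetrakis‑TMS ether F6. Ring closure as in step 21 proceeds through the trienolate F7 and the methoxy dienolate F8 to the tetrakis‑TMS spirodienone F9. Its TMS ethers are removed by citric acid in MeOH at 0 °C, returning the route at 37.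

**Further compounds**

F1 | step 21 | (Z)‑TBS dienol ether of ynone 32 (3‑silyloxy‑dienyne) | C#C/C(O[Si](C)(C)C(C)(C)C)=C(OC)\C=C1[C@H](CO[Si](C)(C)C(C)(C)C)[C@@H](c2ccc(O[Si](C(C)C)(C(C)C)C(C)C)c(OC)c2)O[C@@H]1[C@H](CO[Si](C)(C)C(C)(C)C)Oc1ccc(CCCO[Si](C)(C)C(C)(C)C)cc1OC
F2 | step 12 | free phenol of 22 | C=C([C@H](O)[C@H](C(=O)N1[C@H](Cc2ccccc2)COC1=O)Oc1ccc(CCCO[Si](C)(C)C(C)(C)C)cc1OC)[C@H](CO[Si](C)(C)C(C)(C)C)[C@H](O[Si](C)(C)C(C)(C)C)c1ccc(O)c(OC)c1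
F3 | step 12 | p‑quinone methide derived from F2 | C=C([C@H](O)[C@H](C(=O)N1[C@H](Cc2ccccc2)COC1=O)Oc1ccc(CCCO[Si](C)(C)C(C)(C)C)cc1OC)[C@H](CO[Si](C)(C)C(C)(C)C)C=C1C=CC(=O)C(OC)=C1
F4 | step 12 | oxolane phenol (23 without TIPS) | C=C1[C@H](CO[Si](C)(C)C(C)(C)C)[C@@H](c2ccc(O)c(OC)c2)O[C@@H]1[C@H](C(=O)N1[C@H](Cc2ccccc2)COC1=O)Oc1ccc(CCCO[Si](C)(C)C(C)(C)C)cc1OC
F5 | step 22 | tetraol of 33 | CO/C=C/C(=O)/C(OC)=C/[C@@H]1[C@H](CO)[C@@H](c2ccc(O)c(OC)c2)O[C@@H]1[C@H](CO)Oc1ccc(CCCO)cc1OC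
F6 | step 22 | tetrakis‑TMS ether of F5 | CO/C=C/C(=O)/C(OC)=C/[C@@H]1[C@H](CO[Si](C)(C)C)[C@@H](c2ccc(O[Si](C)(C)C)c(OC)c2)O[C@@H]1[C@H](CO[Si](C)(C)C)Oc1ccc(CCCO[Si](C)(C)C)cc1OC
F7 | step 22 | lithium trienolate of F6 | CO/C=C/C(O[Li])=C(OC)\C=C1[C@H](CO[Si](C)(C)C)[C@@H](c2ccc(O[Si](C)(C)C)c(OC)c2)O[C@@H]1[C@H](CO[Si](C)(C)C)Oc1ccc(CCCO[Si](C)(C)C)cc1OC
F8 | step 22 | lithium methoxy cyclohexadienolate from F7 | COC1=C[C@]2(C(OC)C=C1O[Li])[C@H](CO[Si](C)(C)C)[C@@H](c1ccc(O[Si](C)(C)C)c(OC)c1)O[C@@H]2[C@H](CO[Si](C)(C)C)Oc1ccc(CCCO[Si](C)(C)C)cc1OC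
F9 | step 22 | tetrakis‑TMS spirodienone | COC1=C[C@]2(C=CC1=O)[C@H](CO[Si](C)(C)C)[C@@H](c1ccc(O[Si](C)(C)C)c(OC)c1)O[C@@H]2[C@H](CO[Si](C)(C)C)Oc1ccc(CCCO[Si](C)(C)C)cc1OC
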